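The labdane is cut at the C3–C4 bond of ring A (labdane numbering), between the secondary carbinol C3 and the gem-dimethyl carbon C4. The key step exploits the fact that C4, attached to C5 of ring B, is the isopropenyl carbon of (R)-carvone, whose six-membered ring becomes ring B (C5–C10): hydrogen-atom transfer turns C4 into a tertiary radical that closes ring A onto a C3 aldehyde, creating the C3–C4 bond, the quaternary C4 and the 3β-hydroxyl in one operation. The precursor is carvone bearing at C10 a methyl group and, trans to the isopropenyl group, a 3-oxopropyl chain. Ring B is afterwards oxidised at C6 and the C9 carbinol and butenolide chain are attached.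

Key step: step 4

Remark (numbering): all bicyclic compounds carry labdane numbers (ring A = C1–C5 and C10, ring B = C5–C10, chain C11–C12, butenolide C13–C16); β is the face of the C10 methyl group. Read this way, the target is the 3β,9α-dihydroxy-6β-acetoxy-8α-methyl compound with 5α-H and 10β-CH3.

Remark (assumption): the equatorial 3β-hydroxyl would be acylated before the hindered axial 6β-hydroxyl, so O3 is carried as a TBS ether from step 5 to step 14.

Step 1
Reactants: 1 (R)-(−)-carvone; 2 iodomethane
Product: 4 (5R,6S)-6-methylcarvone (methyl trans to isopropenyl; the minor C6 epimer is carried along), via lithium dienolate of carvone 3 (not isolated)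
Conditions: LiN(i-Pr)2, THF, −78 °C; then MeI, −78 → 0 °C
Reagents that add atoms: iodomethane 2, CI
Why: Kinetic deprotonation at the α′-CH2 (future C10) gives the cross-conjugated lithium dienolate, which is methylated by SN2 enolate alkylation; the configuration of the new methine is irrelevant because step 2 makes this carbon planar again.

Step 2
Reactants: 4 (5R,6S)-6-methylcarvone; 5 allyl bromide
Product: 7 (5S,6S)-6-allyl-6-methylcarvone (allyl trans to isopropenyl), via lithium dienolate of 6-methylcarvone 6 (not isolated)
Conditions: LiN(i-Pr)2, THF, −78 °C; then allyl bromide, DMPU, −78 °C → rt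
Reagents that add atoms: allyl bromide 5, C=CCBr
Why: A second kinetic α′-deprotonation gives the fully substituted dienolate, and enolate alkylation takes place on the face opposite the neighbouring isopropenyl group (1,2-induction well established for 6-alkylcarvones), which sets the quaternary C10 with the three-carbon arm trans to the isopropenyl group.

Step 3
Reactants: 7 (5S,6S)-6-allyl-6-methylcarvone; 8 dioxygen
Product: 9 3-[(1S,6S)-1,3-dimethyl-2-oxo-6-(prop-1-en-2-yl)cyclohex-3-en-1-yl]propanal (6-methyl-6-(3-oxopropyl)carvone, oxopropyl trans to isopropenyl)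
Conditions: PdCl2(PhCN)2 (cat.), CuCl2·2H2O (cat.), AgNO2 (cat.), O2 (1 atm), t-BuOH/MeNO2, rt
Reagents that add atoms: dioxygen 8, O=O
Why: Nitrite-co-catalysed aldehyde-selective (anti-Markovnikov) Wacker oxidation places the oxygen on the terminal carbon of the monosubstituted alkene next to the quaternary centre, a substrate class for which this selectivity is established, while the 1,1-disubstituted isopropenyl group and the enone are poor substrates for divalent palladium.

Step 4
Reactants: 9 3-[(1S,6S)-1,3-dimethyl-2-oxo-6-(prop-1-en-2-yl)cyclohex-3-en-1-yl]propanal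
Product: 10 3β-hydroxy-4,4,8,10β-tetramethyl-5α-octal-7-en-9-one, trans-fused [(4aS,6S,8aS)-6-hydroxy-2,5,5,8a-tetramethyl-4a,5,6,7,8,8a-hexahydronaphthalen-1(4H)-one]
Conditions: Fe(acac)3 (0.3 equiv), PhSiH3 (2.5 equiv), EtOH/ethylene glycol, 60 °C, degassed
Reagents that add atoms: none
Why: An iron hydride formed from Fe(acac)3 and PhSiH3 transfers a hydrogen atom to the terminal CH2 of the isopropenyl group (Markovnikov metal-hydride hydrogen-atom transfer), giving the tertiary radical at C4 that already carries both methyl groups; this nucleophilic radical adds to the carbon of the C3 aldehyde, and the alkoxyl radical is reduced by divalent iron and protonated by ethanol. The closest known reaction type is the iron-hydride reductive radical cyclisation of alkene-tethered ketones and aldehydes to cycloalkanols. Ring A (C1–C5, C10) closes in the 6-exo-trig mode by formation of the C3–C4 bond. The new stereocentre C3 is controlled by a chair transition state built on the trans relationship of C5 and C10, with the aldehyde oxygen pseudo-equatorial and free of 1,3-diaxial contacts with the axial hydrogens on C1 and C5, so the 3β-alcohol should predominate. The step needs hydrogen-atom transfer to the electron-rich 1,1-disubstituted alkene in preference to the electron-poor trisubstituted enone alkene, which the known behaviour of carvone-type substrates towards such hydrides secures; the trans ring fusion is fixed beforehand by the anti allylation of step 2.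

Step 5
Reactants: 10 3β-hydroxy-4,4,8,10β-tetramethyl-5α-octal-7-en-9-one; 11 tert-butyldimethylsilyl triflate
Product: 12 3β-(tert-butyldimethylsilyloxy)-4,4,8,10β-tetramethyl-5α-octal-7-en-9-one
Conditions: TBSOTf, 2,6-lutidine, CH2Cl2, −78 → 0 °C
Reagents that add atoms: tert-butyldimethylsilyl triflate 11, CC(C)(C)[Si](C)(C)OS(=O)(=O)C(F)(F)F
Why: Silyl ether formation with the reactive silyl triflate protects the only hydroxyl group, so that O3 cannot compete in the later acetylation of the hindered O6; the enone is inert to the hindered amine base.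

Step 6
Reactants: 12 3β-TBSO-4,4,8,10β-tetramethyl-5α-octal-7-en-9-one; 13 tert-butyl hydroperoxide
Product: 14 3β-TBSO-4,4,8,10β-tetramethyl-5α-octal-7-ene-6,9-dione
Conditions: Pd(OH)2/C (cat.), t-BuOOH, K2CO3 (0.25 equiv), CH2Cl2, rt
Reagents that add atoms: tert-butyl hydroperoxide 13, CC(C)(C)OO
Why: Palladium/tert-butyl hydroperoxide allylic oxidation of an α,β-enone to the 1,4-enedione: the tert-butylperoxyl radical abstracts a hydrogen from C6, the only CH2 vinylogous to the C9 carbonyl, and the γ-peroxide collapses to the ketone under carbonate, leaving the silyl ether untouched.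

Step 7
Reactants: 14 3β-TBSO-4,4,8,10β-tetramethyl-5α-octal-7-ene-6,9-dione
Product: 15 3β-TBSO-4,4,8α,10β-tetramethyl-5α-decalin-6,9-dione (8β-H)
Conditions: Zn dust, AcOH, rt; then DBU (cat.), CH2Cl2, rt
Reagents that add atoms: none
Why: Zinc in acetic acid reduces only the C7=C8 bond activated by two carbonyl groups (dissolving-metal reduction of an enedione), and C8, which is α to the C9 ketone, equilibrates to the equatorial 8α-methyl epimer that avoids a syn-diaxial contact with the C10 methyl group.

Step 8
Reactants: 15 3β-TBSO-4,4,8α,10β-tetramethyl-5α-decalin-6,9-dione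
Product: 16 3β-TBSO-6β-hydroxy-4,4,8α,10β-tetramethyl-5α-decalin-9-one
Conditions: NaBH4, MeOH/CH2Cl2, −20 °C
Reagents that add atoms: none
Why: Borohydride reduction should discriminate the two ketones because C9 is flanked by a quaternary and a tertiary carbon whereas C6 has a CH2 neighbour, and hydride reaches C6 from the α face because the β face is screened by the syn-axial methyl groups on C10 and C4, which gives the axial 6β-alcohol.

Step 9
Reactants: 16 3β-TBSO-6β-hydroxy-4,4,8α,10β-tetramethyl-5α-decalin-9-one; 17 methyltriphenylphosphonium bromide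
Product: 18 3β-TBSO-9-methylene-4,4,8α,10β-tetramethyl-5α-decalin-6β-ol (exocyclic C9=C11)
Conditions: Ph3PCH3Br, KOtBu, toluene, 90 °C
Reagents that add atoms: methyltriphenylphosphonium bromide 17, C[P+](c1ccccc1)(c1ccccc1)c1ccccc1.[Br-]
Why: Wittig methylenation with the ylide generated by potassium tert-butoxide in hot toluene is the proven protocol for hindered, enolisable ketones; the C6 alkoxide is a spectator and C8 keeps its thermodynamically preferred configuration, which is locked once the carbonyl is gone.

Step 10
Reactants: 18 3β-TBSO-9-methylene-4,4,8α,10β-tetramethyl-5α-decalin-6β-ol; 19 meta-chloroperoxybenzoic acid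
Product: 20 9α,11-epoxide of 18 (spiro-oxirane, oxygen on the α face, C11 on the β face)
Conditions: mCPBA, NaHCO3 (buffer), CH2Cl2, 0 °C
Reagents that add atoms: meta-chloroperoxybenzoic acid 19, OOC(=O)c1cccc(Cl)c1
Why: Prilezhaev epoxidation of the exocyclic alkene occurs from the α face, anti to the adjacent axial C10 methyl group, so that the oxirane oxygen (the future 9α-hydroxyl) is α and C11 is β; the bicarbonate buffer protects the acid-sensitive spiro-oxirane.

Step 11
Reactants: 20 9α,11-epoxide; 21 trimethylsulfonium iodide
Product: 22 3β-TBSO-9β-vinyl-4,4,8α,10β-tetramethyl-5α-decalin-6β,9α-diol (C11=C12)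
Conditions: Me3SI, n-BuLi, THF, −10 °C; then 20, −10 °C → rt
Reagents that add atoms: trimethylsulfonium iodide 21, C[S+](C)C.[I-]
Why: Dimethylsulfonium methylide opens the oxirane by SN2 attack at its CH2 terminus C11 and the γ-alkoxy sulfonium intermediate loses dimethyl sulfide by ylide-mediated elimination, the known one-carbon homologation of epoxides to allylic alcohols; the C9–O bond is never broken, so the 9α configuration is retained.

Step 12
Reactants: 22 3β-TBSO-9β-vinyl-decalin-6β,9α-diol; 23 acetic anhydride
Product: 24 6β-acetate of 22 (3β-TBSO-6β-acetoxy-9β-vinyl-4,4,8α,10β-tetramethyl-5α-decalin-9α-ol)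
Conditions: Ac2O, DMAP, pyridine, 40 °C
Reagents that add atoms: acetic anhydride 23, CC(=O)OC(C)=O
Why: DMAP-catalysed acylation acetylates the secondary 6β-hydroxyl, whereas the tertiary 9α-hydroxyl does not react under these conditions and O3 is blocked as its silyl ether.

Step 13
Reactants: 24 6β-acetate of the vinyl carbinol; 25 3-bromofuran-2(5H)-one
Product: 27 3-O-TBS ether of the target (6β-acetoxy-9α-hydroxy-3β-silyloxy butenolide), via B-alkyl-9-BBN adduct 26 (not isolated)
Conditions: 9-BBN, THF, rt; then 25, Pd(dppf)Cl2 (cat.), AsPh3 (cat.), aq K3PO4, DMF, rt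
Reagents that add atoms: 3-bromofuran-2(5H)-one 25, O=C1OCC=C1Br
Why: Anti-Markovnikov hydroboration of the vinyl group places boron on C12, and B-alkyl Suzuki–Miyaura coupling (oxidative addition of zerovalent palladium into the vinylic C–Br bond of the α-bromobutenolide, base-assisted transmetallation, reductive elimination) forms the C12–C13 bond at room temperature, which the acetate and the lactone tolerate.

Step 14
Reactants: 27 3-O-TBS ether of the target
Product: 28 CNP0513254.1, 6β-acetoxy-3β,9α-dihydroxylabd-13-en-16,15-olide (8α-CH3, 5α-H, 10β-CH3)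
Conditions: HF·pyridine, THF, 0 °C → rt
Reagents that add atoms: none
Why: Fluoride cleaves the Si–O bond under mildly acidic conditions (desilylation) that leave the acetate, the tertiary alcohol and the base-sensitive butenolide intact.

Compound list
1 | (R)-(−)-carvone | CC1=CC[C@H](CC1=O)C(C)=C | starting material
2 | iodomethane | CI | starting material
3 | lithium dienolate of carvone (O–Li on C1, C1=C6 and C2=C3, carvone numbering) | CC1=CC[C@H](C=C1O[Li])C(C)=C | intermediate
4 | (5R,6S)-2,6-dimethyl-5-(prop-1-en-2-yl)cyclohex-2-en-1-one (6-methylcarvone, methyl trans to isopropenyl) | C1C=C(C)C(=O)[C@@H](C)[C@@H]1C(C)=C | intermediate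
5 | allyl bromide (3-bromoprop-1-ene) | C=CCBr | starting material
6 | lithium dienolate of 6-methylcarvone | C1C=C(C)C(O[Li])=C(C)[C@@H]1C(C)=C | intermediate
7 | (5S,6S)-6-allyl-2,6-dimethyl-5-(prop-1-en-2-yl)cyclohex-2-en-1-one (allyl trans to isopropenyl; C5 is unchanged in space, its descriptor changes only through the priority rules) | C1C=C(C)C(=O)[C@@](C)(CC=C)[C@@H]1C(C)=C | intermediate
8 | dioxygen | O=O | starting material
9 | 3-[(1S,6S)-1,3-dimethyl-2-oxo-6-(prop-1-en-2-yl)cyclohex-3-en-1-yl]propanal | C1C=C(C)C(=O)[C@@](C)(CCC=O)[C@@H]1C(C)=C | intermediate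
10 | (4aS,6S,8aS)-6-hydroxy-2,5,5,8a-tetramethyl-4a,5,6,7,8,8a-hexahydronaphthalen-1(4H)-one (3β-hydroxy-7-en-9-one, trans-fused) | C1C=C(C)C(=O)[C@@]2(C)CC[C@H](O)C(C)(C)[C@H]12 | intermediate
11 | tert-butyldimethylsilyl trifluoromethanesulfonate | CC(C)(C)[Si](C)(C)OS(=O)(=O)C(F)(F)F | starting material
12 | 3β-TBS ether of 10 | C1C=C(C)C(=O)[C@@]2(C)CC[C@H](O[Si](C)(C)C(C)(C)C)C(C)(C)[C@H]12 | intermediate
13 | tert-butyl hydroperoxide | CC(C)(C)OO | starting material
14 | 3β-TBSO-7-ene-6,9-dione | O=C1C=C(C)C(=O)[C@@]2(C)CC[C@H](O[Si](C)(C)C(C)(C)C)C(C)(C)[C@H]12 | intermediate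
15 | 3β-TBSO-8α-methyl-6,9-dione (8β-H) | O=C1C[C@@H](C)C(=O)[C@@]2(C)CC[C@H](O[Si](C)(C)C(C)(C)C)C(C)(C)[C@H]12 | intermediate
16 | 3β-TBSO-6β-hydroxy-8α-methyl-9-one | O[C@@H]1C[C@@H](C)C(=O)[C@@]2(C)CC[C@H](O[Si](C)(C)C(C)(C)C)C(C)(C)[C@H]12 | intermediate
17 | methyltriphenylphosphonium bromide | C[P+](c1ccccc1)(c1ccccc1)c1ccccc1.[Br-] | starting material
18 | 3β-TBSO-9-methylene-6β-ol (exocyclic C9=C11) | O[C@@H]1C[C@@H](C)C(=C)[C@@]2(C)CC[C@H](O[Si](C)(C)C(C)(C)C)C(C)(C)[C@H]12 | intermediate
19 | meta-chloroperoxybenzoic acid | OOC(=O)c1cccc(Cl)c1 | starting material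
20 | 3β-TBSO-9α,11-epoxy-6β-ol (spiro-oxirane, O α) | O[C@@H]1C[C@@H](C)[C@]3(CO3)[C@@]2(C)CC[C@H](O[Si](C)(C)C(C)(C)C)C(C)(C)[C@H]12 | intermediate
21 | trimethylsulfonium iodide | C[S+](C)C.[I-] | starting material
22 | 3β-TBSO-9β-vinyl-6β,9α-diol | O[C@@H]1C[C@@H](C)[C@](O)(C=C)[C@@]2(C)CC[C@H](O[Si](C)(C)C(C)(C)C)C(C)(C)[C@H]12 | intermediate
23 | acetic anhydride | CC(=O)OC(C)=O | starting material
24 | 3β-TBSO-6β-acetoxy-9β-vinyl-9α-ol | CC(=O)O[C@@H]1C[C@@H](C)[C@](O)(C=C)[C@@]2(C)CC[C@H](O[Si](C)(C)C(C)(C)C)C(C)(C)[C@H]12 | intermediate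
25 | 3-bromofuran-2(5H)-one | O=C1OCC=C1Br | starting material
26 | B-alkyl-9-BBN adduct of 24 (boron on C12) | CC(=O)O[C@@H]1C[C@@H](C)[C@](O)(CCB3C4CCCC3CCC4)[C@@]2(C)CC[C@H](O[Si](C)(C)C(C)(C)C)C(C)(C)[C@H]12 | intermediate
27 | 3-O-TBS ether of the target | CC(=O)O[C@@H]1C[C@@H](C)[C@](O)(CCC3=CCOC3=O)[C@@]2(C)CC[C@H](O[Si](C)(C)C(C)(C)C)C(C)(C)[C@H]12 | intermediate
28 | CNP0513254.1, 6β-acetoxy-3β,9α-dihydroxylabd-13-en-16,15-olide | CC(=O)O[C@@H]1C[C@@H](C)[C@](O)(CCC2=CCOC2=O)[C@@]2(C)CC[C@H](O)C(C)(C)[C@H]12 | target

Total step count: 14. Longest linear sequence: 14 steps, from 1 to 28; all other inputs are commercial reagents.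

Steps most likely to fail

Step 4. The closed alkoxyl radical may reopen by β-scission to the tertiary radical faster than it is reduced, so that the isopropenyl group is merely hydrogenated. The aldehyde may also be hydrosilylated before the alkene is activated. The fallback sets out from 9. Markovnikov addition of HBr (HBr in AcOH, 0 °C) to the isopropenyl group should give the tertiary bromide F1. Slow addition of Bu3SnH and AIBN in benzene at 80 °C generates the same C4 radical in a tin hydride chain, where the alkoxyl radical formed by 6-exo addition to the aldehyde is quenched at once by the Sn–H bond. This comes back to the route at 10.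

Step 6. Hydrogen abstraction at C6 may be too slow, because the hydrogen aligned with the enone π system is the axial 6β-H, which is shielded by the methyl groups on C10 and C4. The oxidant would then be consumed unproductively or attack the C8 methyl group. The fallback sets out from 12. Soft enolisation towards C6 (TMSOTf, Et3N, CH2Cl2) should give the silyl dienol ether F2. mCPBA oxidises its electron-rich γ terminus in a vinylogous Rubottom oxidation to the 6-hydroxy enone F3 (either C6 epimer serves). Dess–Martin oxidation of F3 comes back to the route at 14.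

Step 11. SN2 attack at C11 may be retarded by the fully substituted C9 and its neighbours. The ylide would then decompose or act as a base, isomerising the oxirane to an allylic alcohol or letting the C6 alkoxide open it across the ring. The fallback sets out from 18 and avoids substitution at C11. Dihydroxylation from the α face (OsO4 cat., NMO, acetone/water) should give the 6β,9α,11-triol F4. TEMPO with PhI(OAc)2 oxidises only the primary alcohol to the α-hydroxy aldehyde F5. Wittig methylenation (Ph3P=CH2, THF, −78 → 0 °C) comes back to the route at 22.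

Further compounds
F1 | step 4 | tertiary bromide, 3-[6-(2-bromopropan-2-yl)-1,3-dimethyl-2-oxocyclohex-3-en-1-yl]propanal with the configuration of 9 | C1C=C(C)C(=O)[C@@](C)(CCC=O)[C@@H]1C(C)(C)Br
F2 | step 6 | silyl dienol ether, 3β-TBSO-9-(trimethylsilyloxy)-6,8-diene | C1=CC(C)=C(O[Si](C)(C)C)[C@@]2(C)CC[C@H](O[Si](C)(C)C(C)(C)C)C(C)(C)[C@H]12
F3 | step 6 | 6-hydroxy enone, 3β-TBSO-6-hydroxy-7-en-9-one (C6 epimer not defined) | OC1C=C(C)C(=O)[C@@]2(C)CC[C@H](O[Si](C)(C)C(C)(C)C)C(C)(C)[C@H]12
F4 | step 11 | 6β,9α,11-triol (3β-TBSO) | O[C@@H]1C[C@@H](C)[C@](O)(CO)[C@@]2(C)CC[C@H](O[Si](C)(C)C(C)(C)C)C(C)(C)[C@H]12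
F5 | step 11 | α-hydroxy aldehyde, 3β-TBSO-6β,9α-dihydroxy-11-al | O[C@@H]1C[C@@H](C)[C@](O)(C=O)[C@@]2(C)CC[C@H](O[Si](C)(C)C(C)(C)C)C(C)(C)[C@H]12
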